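Readings and results come from a simulation with made-up constants; scatter was added.

The delta run, charged with 1.6 equiv of third reagent against 0.70 equiv in the theta run, held more target at 6.00 min, 30.8% against 16.9%, while target plus intermediate B stood at 77.7% against 78.5%.

all flasks: substrate 0.20 M

| run | partner | second reagent | third reagent | remark | time |
|---|---|---|---|---|---|
| theta | 1.1 equiv | 4 equiv | 0.70 equiv | run made earlier |  |
| delta | 1.1 equiv | 4 equiv | 1.6 equiv | run made earlier |  |
| flask | 1.10 equiv | 4.00 equiv | 1.05 equiv |  | 6.0 min |

- theta (time / min: substrate / %, target / %, intermediate B / %): 0.500: 1.9, 15.5, 58.1; 0.833: 0, 16.0, 60.5; 1.50: 0, 16.4, 62.0; 3.00: 0, 16.0, 61.5; 6.00: 1.3, 16.9, 61.6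
- delta (time / min: substrate / %, target / %, intermediate B / %): 0.500: 3.1, 29.2, 45.1; 1.50: 0.3, 30.6, 46.6; 3.00: 0, 30.8, 47.6; 4.00: 0.3, 30.7, 47.7; 6.00: 0, 30.8, 46.9

(scatter of a reading: 0.5 percentage points)

1. the state of affairs at 6.0 min: stopped, and by what, or still going (all of the substrate has reacted / it is still moving / forward and back rates have come level / the second reagent has run out first / the partner has run out first / the third reagent has run out first)
2. share of the substrate used up at 6.0 min
3. target at 6.0 min, in percent of the substrate charged
4. intermediate B at 6.0 min, in percent of the substrate charged

- the numbers in the tables scatter with a standard deviation of 0.5 percentage points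
- the reaction counts as stopped when no species that holds the substrate changes by six tenths of a point or more over the second half of the time

Substrate read 0% and 0% at 3.00 min, so I expected it to be gone from the new flask by 6.0 min, leaving a pool of about 78.1% shared between target and intermediate B. To split the pool I used a balance number, an apparent equilibrium constant, K = [target]/([intermediate B][third reagent]), with the third reagent taken as its charge less the target formed. The theta run read 2.58 L mol⁻¹ and the delta run 2.54 L mol⁻¹, so I carried their mean, 2.56 L mol⁻¹, as the balance number K.

Counting the whole charge of third reagent as free overstates target, which gave an upper bound of 27.3%. Subtracting that overstated target leaves too little reagent, which gave a lower bound of 22.2%. Subtracting the lower bound tightened the top to 23.3%. I committed to target between 22.2% and 23.3%, and intermediate B as the pool less that.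

The forecast, reasoning that “the target comes out of the same pool as B”, gave a single point inside my bracket: all of the substrate has reacted, 100% used, target 22.7%, intermediate B 55.3%.

The flask ended thus: all of the substrate has reacted, with 100% used, target 22.6%, inside my bracket, and intermediate B 54.9%.

    second reagent + intermediate A → intermediate B (k = 0.359 L mol⁻¹ s⁻¹)
    third reagent + intermediate B ⇌ target (K = 2.50 L mol⁻¹, k = 0.662 L mol⁻¹ s⁻¹)
    substrate + second reagent → side product (k = 0.0457 L mol⁻¹ s⁻¹)
    substrate + partner → intermediate A (k = 0.882 L mol⁻¹ s⁻¹)

I ran the same reckoning on a neighbouring flask, charged with 2.60 equiv of third reagent and otherwise unchanged. The whole charge counted as free gave 44.6%, the next pass 41.0%, and the third 41.3%, which left 36.8% for intermediate B. That neighbouring flask held target 40.6% and intermediate B 37.0%.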